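**Plan**

1. Ring labels: A is the 2,4-dihydroxyphenyl ketone ring of chalcone unit 1, B is the 4-hydroxyphenyl ring of unit 1 that carries the biaryl bond, C is the 2,4-dihydroxy-5-aryl ketone ring of unit 2, D is the terminal 4-hydroxyphenyl ring.
2. Retrosynthetic cuts, in order: the four aryl O–CH2OMe acetals; the bond between the ring A ketone carbon and the vinylic CH next to it (opened to a formyl C–H on ring A and a terminal alkyne on ring B); the Cα=Cβ bond of unit 2 (aldol); the ring B–ring C biaryl bond (Suzuki–Miyaura); the ring B–alkyne bond (Sonogashira).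
3. Forward: no ring is formed; the four benzene rings are joined as a chain in the order B (alkyne and boronate installed), B–C, B–C–D, A–B–C–D, then global deprotection.
4. Enabling feature: the hydroxyl on C2 of ring A lies ortho to the ketone carbon. In the aldehyde precursor it binds rhodium as a phenoxide and delivers the neighbouring formyl C–H, so the ketone carbon can enter as CHO and the two vinylic carbons as C≡CH, with no activating group to remove.
5. Stereochemistry: the target has no stereocentre; the E alkene of unit 1 comes from syn addition of H and acyl across the alkyne, the E alkene of unit 2 from thermodynamic control in the aldol dehydration.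

Key step: step 8

Assumption: 2-bromo-4-iodophenol, 1-(5-bromo-2,4-dihydroxyphenyl)ethan-1-one and 4-(methoxymethoxy)benzaldehyde are taken as catalogue compounds, and the hydroxyls ortho to a carbonyl group are left free throughout because their hydrogen bond keeps them out of K2CO3/MOMCl alkylation.

**Step 1**
Reactants: 1 2-bromo-4-iodophenol
Product: 2 2-bromo-4-iodo-1-(methoxymethoxy)benzene
Conditions: MOMCl (1.2 equiv), K2CO3, acetone, 0 °C to rt
Reagents that add atoms: chloromethyl methyl ether (MOMCl), COCCl
Why: Williamson-type O-alkylation of the phenoxide with the reactive α-chloro ether masks the ring B phenol as a base-stable acetal for the metal-mediated steps.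

**Step 2**
Reactants: 2 2-bromo-4-iodo-1-(methoxymethoxy)benzene; 3 ethynyltrimethylsilane
Product: 4 {[3-bromo-4-(methoxymethoxy)phenyl]ethynyl}trimethylsilane
Conditions: PdCl2(PPh3)2 (2 mol%), CuI (4 mol%), Et3N, THF, rt
Reagents that add atoms: none
Why: Sonogashira coupling, in which zerovalent palladium inserts into the C–I bond far faster than into the C–Br bond at room temperature, so the alkyne is placed para to the acetal and the bromide is kept for the biaryl bond.

**Step 3**
Reactants: 4 {[3-bromo-4-(methoxymethoxy)phenyl]ethynyl}trimethylsilane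
Product: 5 2-[2-(methoxymethoxy)-5-[(trimethylsilyl)ethynyl]phenyl]-4,4,5,5-tetramethyl-1,3,2-dioxaborolane
Conditions: B2pin2 (1.1 equiv), PdCl2(dppf) (3 mol%), KOAc, 1,4-dioxane, 85 °C
Reagents that add atoms: bis(pinacolato)diboron, CC1(C)OB(OC1(C)C)B1OC(C)(C)C(C)(C)O1
Why: Miyaura borylation of the aryl bromide under the weak base KOAc, conditions to which the silyl alkyne and the aryl acetal are inert.

**Step 4**
Reactants: 6 1-(5-bromo-2,4-dihydroxyphenyl)ethan-1-one
Product: 7 1-[5-bromo-2-hydroxy-4-(methoxymethoxy)phenyl]ethan-1-one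
Conditions: MOMCl (1.05 equiv), K2CO3, acetone, 0 °C to rt
Reagents that add atoms: chloromethyl methyl ether (MOMCl), COCCl
Why: the C2 hydroxyl is tied up in a hydrogen bond to the acetyl carbonyl, so alkylation with one equivalent of MOMCl should take place at the free, more acidic C4 hydroxyl (regioselective MOM protection).

**Step 5**
Reactants: 5 2-[2-(methoxymethoxy)-5-[(trimethylsilyl)ethynyl]phenyl]-4,4,5,5-tetramethyl-1,3,2-dioxaborolane; 7 1-[5-bromo-2-hydroxy-4-(methoxymethoxy)phenyl]ethan-1-one
Product: 8 1-[2-hydroxy-4-(methoxymethoxy)-5-{2-(methoxymethoxy)-5-[(trimethylsilyl)ethynyl]phenyl}phenyl]ethan-1-one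
Conditions: Pd(OAc)2 (3 mol%), SPhos (6 mol%), K3PO4, toluene/H2O, 80 °C
Reagents that add atoms: none
Why: Suzuki–Miyaura coupling fixes the ring B–ring C bond at the two pre-functionalised carbons, the electron-rich biaryl phosphine serving the di-ortho-oxygenated pair; any loss of the silyl cap under the aqueous base is harmless because step 6 removes it anyway.

**Step 6**
Reactants: 8 1-[2-hydroxy-4-(methoxymethoxy)-5-{2-(methoxymethoxy)-5-[(trimethylsilyl)ethynyl]phenyl}phenyl]ethan-1-one; 9 4-(methoxymethoxy)benzaldehyde
Product: 11 alkynyl chalcone (E)-1-[5-[5-ethynyl-2-(methoxymethoxy)phenyl]-2-hydroxy-4-(methoxymethoxy)phenyl]-3-[4-(methoxymethoxy)phenyl]prop-2-en-1-one, via desilylated alkynyl ketone 10 (not isolated)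
Conditions: KOH (excess), EtOH/H2O, rt; aq NH4Cl work-up
Reagents that add atoms: none
Why: Claisen–Schmidt condensation (aldol addition, then E1cB dehydration) should give the thermodynamically favoured E enone while hydroxide cleaves the alkynyl C–Si bond in the same flask, the aryl acetals and the terminal alkyne being stable to cold ethanolic KOH.

**Step 7**
Reactants: 12 2,4-dihydroxybenzaldehyde
Product: 13 2-hydroxy-4-(methoxymethoxy)benzaldehyde
Conditions: MOMCl (1.05 equiv), K2CO3, acetone, 0 °C to rt
Reagents that add atoms: chloromethyl methyl ether (MOMCl), COCCl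
Why: as in step 4, the C2 hydroxyl is hydrogen-bonded to the formyl oxygen, so regioselective MOM protection should occur at the C4 hydroxyl and leave the rhodium-binding phenol free.

**Step 8**
Reactants: 11 (E)-1-[5-[5-ethynyl-2-(methoxymethoxy)phenyl]-2-hydroxy-4-(methoxymethoxy)phenyl]-3-[4-(methoxymethoxy)phenyl]prop-2-en-1-one; 13 2-hydroxy-4-(methoxymethoxy)benzaldehyde (1.3 equiv)
Product: 14 (E)-1-[2-hydroxy-4-(methoxymethoxy)phenyl]-3-[3-[4-hydroxy-2-(methoxymethoxy)-5-[(E)-3-[4-(methoxymethoxy)phenyl]prop-2-enoyl]phenyl]-4-(methoxymethoxy)phenyl]prop-2-en-1-one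
Conditions: [RhCl(cod)]2 (2.5 mol%), 1,1'-bis(diphenylphosphino)ferrocene (dppf, 5 mol%), Na2CO3 (10 mol%), toluene, 90 °C, slow addition of 11
Reagents that add atoms: none
Why: Na2CO3 turns the C2 hydroxyl of 13 into a rhodium phenoxide, and oxidative addition of the adjacent formyl C–H to monovalent rhodium gives a five-membered acyl(hydrido) chelate of trivalent rhodium whose O–Rh bond holds the acyl group and suppresses decarbonylation; syn hydrometalation of the terminal alkyne of 11 and C–C reductive elimination then forge the carbonyl–Cα bond. The closest known reaction type is the rhodium-catalysed, chelation-assisted intermolecular hydroacylation of alkynes with salicylaldehydes to give 2-alkenoylphenols. No ring is closed and no stereocentre is formed; the E geometry follows from delivery of H and acyl to the same side of the triple bond, which places the aroyl group trans to ring B. The step needs regioselectivity (acyl to the terminal alkyne carbon, not to the carbon bearing ring B), which the unsubstituted alkyne terminus and the bulky dppf-bound acyl rhodium fragment should secure by placing rhodium on the less hindered carbon, the sense that is also electronically preferred for aryl alkynes. It also needs chemoselectivity for the alkyne over the enone of unit 2, secured because only 13 carries a formyl C–H next to a chelating phenol and an alkyne inserts far faster than a 1,2-disubstituted enone. Every atom of both partners ends up in 14, so nothing but the acetals has to be removed afterwards.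

**Step 9**
Reactants: 14 (E)-1-[2-hydroxy-4-(methoxymethoxy)phenyl]-3-[3-[4-hydroxy-2-(methoxymethoxy)-5-[(E)-3-[4-(methoxymethoxy)phenyl]prop-2-enoyl]phenyl]-4-(methoxymethoxy)phenyl]prop-2-en-1-one
Product: 15 target bichalcone (E)-1-(2,4-dihydroxyphenyl)-3-[3-[2,4-dihydroxy-5-[(E)-3-(4-hydroxyphenyl)prop-2-enoyl]phenyl]-4-hydroxyphenyl]prop-2-en-1-one
Conditions: HCl (3 M aq), MeOH/THF, 50 °C
Reagents that add atoms: none
Why: acid-catalysed transacetalisation to methanol (MOM cleavage) should release the four phenols without touching the E enones, mild warming and short contact limiting oxa-Michael ring closure of the 2'-hydroxychalcone units.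

**Compound list**

1 | 2-bromo-4-iodophenol | Oc1ccc(I)cc1Br | starting material
2 | 2-bromo-4-iodo-1-(methoxymethoxy)benzene | COCOc1ccc(I)cc1Br | intermediate
3 | ethynyltrimethylsilane | C#C[Si](C)(C)C | starting material
4 | {[3-bromo-4-(methoxymethoxy)phenyl]ethynyl}trimethylsilane | COCOc1ccc(C#C[Si](C)(C)C)cc1Br | intermediate
5 | 2-[2-(methoxymethoxy)-5-[(trimethylsilyl)ethynyl]phenyl]-4,4,5,5-tetramethyl-1,3,2-dioxaborolane | COCOc1ccc(C#C[Si](C)(C)C)cc1B1OC(C)(C)C(C)(C)O1 | intermediate
6 | 1-(5-bromo-2,4-dihydroxyphenyl)ethan-1-one | CC(=O)c1cc(Br)c(O)cc1O | starting material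
7 | 1-[5-bromo-2-hydroxy-4-(methoxymethoxy)phenyl]ethan-1-one | CC(=O)c1cc(Br)c(OCOC)cc1O | intermediate
8 | 1-[2-hydroxy-4-(methoxymethoxy)-5-{2-(methoxymethoxy)-5-[(trimethylsilyl)ethynyl]phenyl}phenyl]ethan-1-one | CC(=O)c1cc(-c2cc(C#C[Si](C)(C)C)ccc2OCOC)c(OCOC)cc1O | intermediate
9 | 4-(methoxymethoxy)benzaldehyde | COCOc1ccc(C=O)cc1 | starting material
10 | 1-[5-[5-ethynyl-2-(methoxymethoxy)phenyl]-2-hydroxy-4-(methoxymethoxy)phenyl]ethan-1-one (desilylated alkynyl ketone, not isolated) | CC(=O)c1cc(-c2cc(C#C)ccc2OCOC)c(OCOC)cc1O | intermediate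
11 | (E)-1-[5-[5-ethynyl-2-(methoxymethoxy)phenyl]-2-hydroxy-4-(methoxymethoxy)phenyl]-3-[4-(methoxymethoxy)phenyl]prop-2-en-1-one | C#Cc1ccc(OCOC)c(-c2cc(C(=O)/C=C/c3ccc(OCOC)cc3)c(O)cc2OCOC)c1 | intermediate
12 | 2,4-dihydroxybenzaldehyde | O=Cc1ccc(O)cc1O | starting material
13 | 2-hydroxy-4-(methoxymethoxy)benzaldehyde | COCOc1ccc(C=O)c(O)c1 | intermediate
14 | (E)-1-[2-hydroxy-4-(methoxymethoxy)phenyl]-3-[3-[4-hydroxy-2-(methoxymethoxy)-5-[(E)-3-[4-(methoxymethoxy)phenyl]prop-2-enoyl]phenyl]-4-(methoxymethoxy)phenyl]prop-2-en-1-one | O=C(/C=C/c1ccc(OCOC)c(-c2cc(C(=O)/C=C/c3ccc(OCOC)cc3)c(O)cc2OCOC)c1)c1ccc(OCOC)cc1O | intermediate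
15 | (E)-1-(2,4-dihydroxyphenyl)-3-[3-[2,4-dihydroxy-5-[(E)-3-(4-hydroxyphenyl)prop-2-enoyl]phenyl]-4-hydroxyphenyl]prop-2-en-1-one | O=C(/C=C/c1ccc(O)c(-c2cc(C(=O)/C=C/c3ccc(O)cc3)c(O)cc2O)c1)c1ccc(O)cc1O | target

**Step count and risks**

Total step count: 9. Longest linear sequence: 7 steps (steps 1, 2, 3, 5, 6, 8, 9).

Most likely to fail, first: step 8. The hydride may insert with the reverse regiochemistry (rhodium on the carbon bearing ring B), which leads to the branched 1,1-disubstituted enone. Rhodium-mediated oligomerisation of the electron-rich aryl alkyne and decarbonylation of the aldehyde may also compete. The fallback builds unit 1 by olefin cross-metathesis at the Cα=Cβ bond instead; it sets out from 11 and 13 and comes back at 14. Semihydrogenation of 11 (H2, Pd/CaCO3 poisoned with Pb(OAc)2, quinoline, EtOAc, rt) should give the styrene (E)-1-[5-[5-ethenyl-2-(methoxymethoxy)phenyl]-2-hydroxy-4-(methoxymethoxy)phenyl]-3-[4-(methoxymethoxy)phenyl]prop-2-en-1-one F1. Addition of vinylmagnesium bromide (2.2 equiv, THF, 0 °C) to 13 should give the racemic allylic alcohol 2-(1-hydroxyprop-2-en-1-yl)-5-(methoxymethoxy)phenol F2, which MnO2 in CH2Cl2 should oxidise to the aryl vinyl ketone 1-[2-hydroxy-4-(methoxymethoxy)phenyl]prop-2-en-1-one F3. Cross-metathesis of F1 with an excess of freshly made F3 (second-generation Hoveyda–Grubbs catalyst, CH2Cl2, 40 °C) should give 14 as the E isomer, the 1,2-disubstituted enone of unit 2 being inert to the ruthenium carbene.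

Second: step 5. Protodeboronation of the electron-rich ortho-alkoxy boronate may outrun a slow oxidative addition into the bromide of 7, whose phenol is ionised by the base. Early loss of the silyl cap may also open palladium-mediated coupling at the free alkyne. The fallback is a base-free Stille coupling; it sets out from 4 and 7 and comes back at 8. Bromine–lithium exchange on 4 (n-BuLi, THF, −78 °C) and quenching with Bu3SnCl should give tributyl{2-(methoxymethoxy)-5-[(trimethylsilyl)ethynyl]phenyl}stannane F4. Coupling of F4 with 7 (Pd(PPh3)4, CuI, DMF, 90 °C) under neutral, anhydrous conditions should give 8 with the phenol protonated and the silyl group untouched.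

Third: step 9. Acid-promoted oxa-Michael ring closure of the two 2'-hydroxychalcone units to chroman-4-ones may accompany the slow cleavage of four acetals and leave a mixture of ring and chain isomers. The fallback accepts the ring closure and reverses it afterwards; it sets out from 14 and comes back at 15. The acid treatment is pushed (HCl, MeOH, reflux) until all acetals are gone, in the limit to the doubly cyclised 7-hydroxy-2-[4-hydroxy-3-[7-hydroxy-2-(4-hydroxyphenyl)-4-oxochroman-6-yl]phenyl]chroman-4-one F5, a mixture of stereoisomers at the two C2 centres. The crude material is then opened in aqueous KOH/MeOH at rt under argon by E1cB retro-oxa-Michael reaction of both rings, the open chalcone being favoured as its polyphenolate because neither unit has a 6'-oxygen. Cold acidification should return 15.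

**Further compounds**

F1 | step 8 | (E)-1-[5-[5-ethenyl-2-(methoxymethoxy)phenyl]-2-hydroxy-4-(methoxymethoxy)phenyl]-3-[4-(methoxymethoxy)phenyl]prop-2-en-1-one | C=Cc1ccc(OCOC)c(-c2cc(C(=O)/C=C/c3ccc(OCOC)cc3)c(O)cc2OCOC)c1
F2 | step 8 | 2-(1-hydroxyprop-2-en-1-yl)-5-(methoxymethoxy)phenol (racemic) | C=CC(O)c1ccc(OCOC)cc1O
F3 | step 8 | 1-[2-hydroxy-4-(methoxymethoxy)phenyl]prop-2-en-1-one | C=CC(=O)c1ccc(OCOC)cc1O
F4 | step 5 | tributyl{2-(methoxymethoxy)-5-[(trimethylsilyl)ethynyl]phenyl}stannane | CCCC[Sn](CCCC)(CCCC)c1cc(C#C[Si](C)(C)C)ccc1OCOC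
F5 | step 9 | 7-hydroxy-2-[4-hydroxy-3-[7-hydroxy-2-(4-hydroxyphenyl)-4-oxochroman-6-yl]phenyl]chroman-4-one (mixture of stereoisomers) | O=C1CC(c2ccc(O)c(-c3cc4C(=O)CC(c5ccc(O)cc5)Oc4cc3O)c2)Oc2cc(O)ccc12
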